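**Plan**
Ring A (the benzene ring) is numbered by position: 1 carries the bridging CH2, 2 an OH, 3 the prenyl group, 4 an OH, 5 the isobutyryl group, 6 an OH; ring B is the pyranone.
Cuts: first the O–Si and O–CH2 protecting bonds, then the bond from position 5 to the acyl carbon (brought in ortho to the oxygen on position 6), then the ring A bonds between positions 6 and 1 and between positions 2 and 3. The last cut splits ring A into a 2-prenyl-3-siloxycyclobutenone (positions 3 to 6) and a siloxyalkyne (positions 1 and 2) that already bears the pyranonylmethyl group.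
Enabling feature: oxygen on positions 2, 4 and 6 of ring A alternates with carbon on positions 1, 3 and 5, which is the pattern a 3-oxy vinylketene and an ynol ether deliver, each substituent riding on a defined partner.
Forward: ring B is made first (silyl enol ether of pentan-3-one plus propargylmalonyl dichloride) and its alkyne terminus is oxidised to the siloxyalkyne. The cyclobutenone comes from a prenyl-substituted siloxyalkyne and ketene. Benzannulation closes ring A, the acyl group is built on position 5 by ortho-formylation, isopropyl addition and oxidation, and fluoride frees the four hydroxyls.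
Stereochemistry: the target has no stereocentre and no stereogenic alkene; the transient centres (the quaternary carbon of 18 and the carbinol carbon of 24) are racemic and are erased by ring opening and by oxidation.

Key step: step 9

Assumption: the lithium pyranonolate formed in step 5 is taken to be alkylated by the chloromethyl ether at its 4-oxygen (2-pyranone retained); a 2-O-alkylated 4-pyranone isomer, if formed, would be removed by chromatography.

Abbreviations: TIPS = triisopropylsilyl; SEM = 2-(trimethylsilyl)ethoxymethyl; Pyr = 6-ethyl-5-methyl-2-oxo-4-(SEM-oxy)-2H-pyran-3-yl.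

**Route**

Step 1
Reactants: 1 diethyl 2-(prop-2-yn-1-yl)propanedioate (diethyl propargylmalonate)
Product: 2 2-(prop-2-yn-1-yl)propanedioic acid
Conditions: KOH (2.5 equiv), EtOH–H2O, rt; then aq. HCl to pH 1
Reagents that add atoms: potassium hydroxide, [K+].[OH-]
Why: Ester saponification by acyl–oxygen cleavage should be clean because the terminal alkyne is inert to aqueous hydroxide at room temperature.

Step 2
Reactants: 2 2-(prop-2-yn-1-yl)propanedioic acid
Product: 3 2-(prop-2-yn-1-yl)propanedioyl dichloride
Conditions: (COCl)2 (2.4 equiv), DMF (cat.), CH2Cl2, 0 °C → rt; volatiles removed, used crude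
Reagents that add atoms: oxalyl chloride, ClC(=O)C(=O)Cl
Why: Acid chloride formation through the Vilsmeier-type chloroiminium catalyst is standard for monosubstituted malonic acids and leaves the alkyne untouched.

Step 3
Reactants: 4 pentan-3-one
Product: 5 trimethyl(pent-2-en-3-yloxy)silane (E/Z mixture used as such)
Conditions: Me3SiOTf (1.05 equiv), Et3N (1.3 equiv), CH2Cl2, 0 °C; distillation
Reagents that add atoms: trimethylsilyl trifluoromethanesulfonate, C[Si](C)(C)OS(=O)(=O)C(F)(F)F
Why: Soft enolisation and O-silylation of a symmetrical ketone can give only one constitutional silyl enol ether, and both alkene isomers lead to the same pyranone.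

Step 4
Reactants: 3 2-(prop-2-yn-1-yl)propanedioyl dichloride; 5 trimethyl(pent-2-en-3-yloxy)silane
Product: 6 6-ethyl-4-hydroxy-5-methyl-3-(prop-2-yn-1-yl)-2H-pyran-2-one
Conditions: Et2O, −78 °C → rt, 24 h; extraction into aq. NaHCO3, reprecipitation with HCl
Reagents that add atoms: none
Why: C-acylation of the silyl enol ether by one acid chloride and O-acylation of the resulting enol by the other (silyl enol ether–malonyl dichloride pyranone synthesis) should close ring B with ethyl, methyl, hydroxyl and propargyl groups in place.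

Step 5
Reactants: 6 6-ethyl-4-hydroxy-5-methyl-3-(prop-2-yn-1-yl)-2H-pyran-2-one
Product: 9 6-ethyl-5-methyl-3-[3-(triisopropylsilyloxy)prop-2-yn-1-yl]-4-{[2-(trimethylsilyl)ethoxy]methoxy}-2H-pyran-2-one, via dilithium ynolate–pyranonolate 7 (not isolated), via lithium pyranonolate siloxyalkyne 8 (not isolated)
Conditions: LiN(SiMe3)2 (1.05 equiv) then n-BuLi (1.0 equiv), THF, −78 °C; t-BuOOLi (1.2 equiv, from t-BuOOH and LiN(SiMe3)2), −78 → −10 °C; i-Pr3SiOTf (1.1 equiv), −78 °C; Me3SiCH2CH2OCH2Cl (2.5 equiv), DMPU, −78 → 0 °C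
Reagents that add atoms: tert-butyl hydroperoxide, CC(C)(C)OO; triisopropylsilyl trifluoromethanesulfonate, CC(C)[Si](OS(=O)(=O)C(F)(F)F)(C(C)C)C(C)C; 2-(trimethylsilyl)ethoxymethyl chloride, C[Si](C)(C)CCOCCl
Why: Removing the acidic 4-OH proton first turns ring B into an electron-rich pyranonolate that resists deprotonation at its 6-ethyl group and nucleophilic attack, so the second base equivalent should metalate only the terminal alkyne, after which acetylide-to-ynolate oxidation by lithium tert-butyl peroxide, O-silylation of the far more nucleophilic ynolate oxygen by the hindered silyl triflate and O-alkylation of the remaining pyranonolate by the chloromethyl ether follow in one flask.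

Step 6
Reactants: 10 1-bromo-3-methylbut-2-ene (prenyl bromide)
Product: 11 5-methylhex-4-en-1-yne
Conditions: HC≡CMgBr (1.5 equiv, 0.5 M in THF), CuCl (5 mol %), THF, 0 → 45 °C; fractional distillation
Reagents that add atoms: ethynylmagnesium bromide, C#C[Mg]Br
Why: Copper-catalysed coupling of an alkynyl Grignard reagent with a primary allylic bromide should give the skipped enyne by attack at the unhindered CH2 terminus, the excess Grignard reagent limiting double alkylation.

Step 7
Reactants: 11 5-methylhex-4-en-1-yne
Product: 13 triisopropyl[(5-methylhex-4-en-1-yn-1-yl)oxy]silane, via lithium ynolate 12 (not isolated)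
Conditions: n-BuLi (1.05 equiv), THF, −78 °C; t-BuOOLi (1.2 equiv, from t-BuOOH and LiN(SiMe3)2), −78 → −10 °C; i-Pr3SiOTf (1.2 equiv), −78 → 0 °C
Reagents that add atoms: tert-butyl hydroperoxide, CC(C)(C)OO; triisopropylsilyl trifluoromethanesulfonate, CC(C)[Si](OS(=O)(=O)C(F)(F)F)(C(C)C)C(C)C
Why: Oxidation of a lithium acetylide by lithium tert-butyl peroxide to the ynolate and O-silylation with a bulky silyl triflate is the standard route from a terminal alkyne to a triisopropylsiloxyalkyne, and the trisubstituted alkene is inert to the peroxide.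

Step 8
Reactants: 13 triisopropyl[(5-methylhex-4-en-1-yn-1-yl)oxy]silane; 14 acetone (ketene source)
Product: 16 2-(3-methylbut-2-en-1-yl)-3-(triisopropylsilyloxy)cyclobut-2-en-1-one, via ketene 15 (not isolated)
Conditions: acetone pyrolysed in a hot-wire ketene generator (ca. 700 °C); ketene stream passed into 13, CH2Cl2, 0 °C → rt
Reagents that add atoms: none
Why: Thermal ketene–ynol ether [2+2] cycloaddition, in which the alkyne carbon remote from oxygen bonds to the ketene carbonyl carbon, should give the 2-alkyl-3-siloxycyclobutenone as a single regioisomer, and the isolated trisubstituted alkene does not react with unactivated ketene.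

Step 9
Reactants: 9 6-ethyl-5-methyl-3-[3-(triisopropylsilyloxy)prop-2-yn-1-yl]-4-{[2-(trimethylsilyl)ethoxy]methoxy}-2H-pyran-2-one; 16 2-(3-methylbut-2-en-1-yl)-3-(triisopropylsilyloxy)cyclobut-2-en-1-one
Product: 21 6-ethyl-3-{[6-hydroxy-3-(3-methylbut-2-en-1-yl)-2,4-bis(triisopropylsilyloxy)phenyl]methyl}-5-methyl-4-{[2-(trimethylsilyl)ethoxy]methoxy}-2H-pyran-2-one, via vinylketene 17 (not isolated), via vinylcyclobutenone 18 (not isolated), via dienylketene 19 (not isolated), via cyclohexadienone 20 (not isolated)
Conditions: 16 (1.0 equiv), 9 (1.2 equiv), toluene, 110 °C, sealed tube, Ar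
Reagents that add atoms: none
Why: Four-electron electrocyclic opening of 16 gives siloxyvinylketene 17, whose ketene C=C adds siloxyalkyne 9 in a [2+2] cycloaddition to vinylcyclobutenone 18 (new ring A bonds between positions 6 and 1 and between positions 2 and 3); a second four-electron opening gives dienylketene 19, which closes to cyclohexadienone 20 and tautomerises to phenol 21. The closest known reaction type is the Danheiser benzannulation of cyclobutenones with trialkylsiloxyalkynes, and thermal opening of 3-oxygenated cyclobutenones to vinylketenes is established in squarate-derived ring expansions. Ring A is closed by a thermal disrotatory six-electron electrocyclisation of the dienylketene, which re-forms the bond between positions 5 and 6 that the first ring opening broke. No stereocentre survives, since the racemic quaternary carbon of 18 is lost again on ring opening. The required regiochemistry is fixed by the polarisation of the siloxyalkyne, whose carbon remote from oxygen attacks the ketene carbonyl carbon; chemoselectivity rests on the fully substituted, SEM-capped ring B, which has no acidic OH to protonate the ynol ether and is too electron-poor and hindered to engage ketene or alkyne at this temperature. A silyl ether was chosen for the oxygen on position 4 because it is a weaker donor than an alkyl ether, so less push–pull stabilisation has to be overcome in opening 16, and because it leaves together with the silyl group on the position 2 oxygen in the last step.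

Step 10
Reactants: 21 6-ethyl-3-{[6-hydroxy-3-(3-methylbut-2-en-1-yl)-2,4-bis(triisopropylsilyloxy)phenyl]methyl}-5-methyl-4-{[2-(trimethylsilyl)ethoxy]methoxy}-2H-pyran-2-one
Product: 23 2-hydroxy-5-(3-methylbut-2-en-1-yl)-3-(Pyr-methyl)-4,6-bis(triisopropylsilyloxy)benzaldehyde, via hydroxymethylphenol 22 (not isolated)
Conditions: MgCl2 (3 equiv), Et3N (6 equiv), (CH2O)n (8 equiv), THF, reflux; aq. NH4Cl
Reagents that add atoms: paraformaldehyde (as formaldehyde), C=O
Why: In this Casnati–Skattebøl ortho-formylation the magnesium phenoxide of the oxygen on position 6 should deliver formaldehyde through a six-membered chelate to position 5, the only free ring carbon, and a second formaldehyde oxidises the hydroxymethyl intermediate by hydride transfer, all under basic conditions that spare the prenyl group, the silyl ethers and the acetal on ring B.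

Step 11
Reactants: 23 2-hydroxy-5-(3-methylbut-2-en-1-yl)-3-(Pyr-methyl)-4,6-bis(triisopropylsilyloxy)benzaldehyde
Product: 24 1-[2-hydroxy-5-(3-methylbut-2-en-1-yl)-3-(Pyr-methyl)-4,6-bis(triisopropylsilyloxy)phenyl]-2-methylpropan-1-ol (racemic)
Conditions: i-PrMgCl (2.5 equiv), LaCl3·2LiCl (1 equiv), THF, −78 → −20 °C; aq. NH4Cl
Reagents that add atoms: isopropylmagnesium chloride, CC(C)[Mg]Cl
Why: Grignard 1,2-addition should occur at the aldehyde, the most electrophilic carbonyl present (the first equivalent only deprotonates the phenol, and the tetrasubstituted 4-alkoxypyranone is a hindered, deactivated vinylogous carbonate), giving a racemic carbinol whose stereocentre is erased in the next step, with the lanthanum salt suppressing β-hydride reduction.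

Step 12
Reactants: 24 1-[2-hydroxy-5-(3-methylbut-2-en-1-yl)-3-(Pyr-methyl)-4,6-bis(triisopropylsilyloxy)phenyl]-2-methylpropan-1-ol
Product: 25 1-[2-hydroxy-5-(3-methylbut-2-en-1-yl)-3-(Pyr-methyl)-4,6-bis(triisopropylsilyloxy)phenyl]-2-methylpropan-1-one
Conditions: MnO2 (activated, 20 equiv), CH2Cl2, rt
Reagents that add atoms: none
Why: Benzylic alcohol oxidation with MnO2 is selective for the electron-rich benzylic carbinol and should leave the phenol, the prenyl alkene and the silicon groups alone, the ketone being stabilised by its hydrogen bond to the hydroxyl on position 6.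

Step 13
Reactants: 25 1-[2-hydroxy-5-(3-methylbut-2-en-1-yl)-3-(Pyr-methyl)-4,6-bis(triisopropylsilyloxy)phenyl]-2-methylpropan-1-one
Product: 26 6-ethyl-4-hydroxy-5-methyl-3-{[2,4,6-trihydroxy-3-(3-methylbut-2-en-1-yl)-5-(2-methylpropanoyl)phenyl]methyl}-2H-pyran-2-one (CNP0152348.0)
Conditions: Bu4NF (6 equiv), THF–DMPU, 0 → 40 °C, Ar; aq. NH4Cl
Reagents that add atoms: none
Why: Fluoride should cleave both aryl silyl ethers and trigger β-elimination of the SEM group from the vinylogous acid oxygen (as for SEM esters) in one non-acidic operation, so the prenyl group flanked by two free hydroxyls cannot cyclise to a chroman.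

**Compound list**

1 | diethyl 2-(prop-2-yn-1-yl)propanedioate | CCOC(=O)C(CC#C)C(=O)OCC | starting material
2 | 2-(prop-2-yn-1-yl)propanedioic acid | OC(=O)C(CC#C)C(=O)O | intermediate
3 | 2-(prop-2-yn-1-yl)propanedioyl dichloride | ClC(=O)C(CC#C)C(=O)Cl | intermediate
4 | pentan-3-one | CCC(=O)CC | starting material
5 | trimethyl(pent-2-en-3-yloxy)silane (E/Z mixture) | CC=C(CC)O[Si](C)(C)C | intermediate
6 | 6-ethyl-4-hydroxy-5-methyl-3-(prop-2-yn-1-yl)-2H-pyran-2-one | CCc1oc(=O)c(CC#C)c(O)c1C | intermediate
7 | dilithium 3-(6-ethyl-5-methyl-4-oxido-2-oxo-2H-pyran-3-yl)prop-1-yn-1-olate | [Li+].[Li+].CCc1oc(=O)c(CC#C[O-])c([O-])c1C | intermediate (not isolated)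
8 | lithium 6-ethyl-5-methyl-2-oxo-3-[3-(triisopropylsilyloxy)prop-2-yn-1-yl]-2H-pyran-4-olate | [Li+].CCc1oc(=O)c(CC#CO[Si](C(C)C)(C(C)C)C(C)C)c([O-])c1C | intermediate (not isolated)
9 | 6-ethyl-5-methyl-3-[3-(triisopropylsilyloxy)prop-2-yn-1-yl]-4-{[2-(trimethylsilyl)ethoxy]methoxy}-2H-pyran-2-one | CCc1oc(=O)c(CC#CO[Si](C(C)C)(C(C)C)C(C)C)c(OCOCC[Si](C)(C)C)c1C | intermediate
10 | 1-bromo-3-methylbut-2-ene | CC(C)=CCBr | starting material
11 | 5-methylhex-4-en-1-yne | CC(C)=CCC#C | intermediate
12 | lithium 5-methylhex-4-en-1-yn-1-olate | [Li+].[O-]C#CCC=C(C)C | intermediate (not isolated)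
13 | triisopropyl[(5-methylhex-4-en-1-yn-1-yl)oxy]silane | CC(C)=CCC#CO[Si](C(C)C)(C(C)C)C(C)C | intermediate
14 | acetone | CC(C)=O | starting material
15 | ketene (ethenone) | C=C=O | intermediate (not isolated)
16 | 2-(3-methylbut-2-en-1-yl)-3-(triisopropylsilyloxy)cyclobut-2-en-1-one | O=C1CC(O[Si](C(C)C)(C(C)C)C(C)C)=C1CC=C(C)C | intermediate
17 | 2-(3-methylbut-2-en-1-yl)-3-(triisopropylsilyloxy)buta-1,3-dien-1-one | O=C=C(CC=C(C)C)C(=C)O[Si](C(C)C)(C(C)C)C(C)C | intermediate (not isolated)
18 | 4-(3-methylbut-2-en-1-yl)-2-(Pyr-methyl)-3-(triisopropylsilyloxy)-4-[1-(triisopropylsilyloxy)ethenyl]cyclobut-2-en-1-one (racemic) | O=C1C(Cc2c(OCOCC[Si](C)(C)C)c(C)c(CC)oc2=O)=C(O[Si](C(C)C)(C(C)C)C(C)C)C1(CC=C(C)C)C(=C)O[Si](C(C)C)(C(C)C)C(C)C | intermediate (not isolated)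
19 | (3E)-4-(3-methylbut-2-en-1-yl)-2-(Pyr-methyl)-3,5-bis(triisopropylsilyloxy)hexa-1,3,5-trien-1-one (ketene and vinyl groups cis) | O=C=C(Cc1c(OCOCC[Si](C)(C)C)c(C)c(CC)oc1=O)/C(O[Si](C(C)C)(C(C)C)C(C)C)=C(\C(=C)O[Si](C(C)C)(C(C)C)C(C)C)CC=C(C)C | intermediate (not isolated)
20 | 4-(3-methylbut-2-en-1-yl)-2-(Pyr-methyl)-3,5-bis(triisopropylsilyloxy)cyclohexa-2,4-dien-1-one | O=C1CC(O[Si](C(C)C)(C(C)C)C(C)C)=C(CC=C(C)C)C(O[Si](C(C)C)(C(C)C)C(C)C)=C1Cc2c(OCOCC[Si](C)(C)C)c(C)c(CC)oc2=O | intermediate (not isolated)
21 | 6-ethyl-3-{[6-hydroxy-3-(3-methylbut-2-en-1-yl)-2,4-bis(triisopropylsilyloxy)phenyl]methyl}-5-methyl-4-{[2-(trimethylsilyl)ethoxy]methoxy}-2H-pyran-2-one | Oc1cc(O[Si](C(C)C)(C(C)C)C(C)C)c(CC=C(C)C)c(O[Si](C(C)C)(C(C)C)C(C)C)c1Cc2c(OCOCC[Si](C)(C)C)c(C)c(CC)oc2=O | intermediate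
22 | 2-(hydroxymethyl)-4-(3-methylbut-2-en-1-yl)-6-(Pyr-methyl)-3,5-bis(triisopropylsilyloxy)phenol | OCc1c(O)c(Cc2c(OCOCC[Si](C)(C)C)c(C)c(CC)oc2=O)c(O[Si](C(C)C)(C(C)C)C(C)C)c(CC=C(C)C)c1O[Si](C(C)C)(C(C)C)C(C)C | intermediate (not isolated)
23 | 2-hydroxy-5-(3-methylbut-2-en-1-yl)-3-(Pyr-methyl)-4,6-bis(triisopropylsilyloxy)benzaldehyde | O=Cc1c(O)c(Cc2c(OCOCC[Si](C)(C)C)c(C)c(CC)oc2=O)c(O[Si](C(C)C)(C(C)C)C(C)C)c(CC=C(C)C)c1O[Si](C(C)C)(C(C)C)C(C)C | intermediate
24 | 1-[2-hydroxy-5-(3-methylbut-2-en-1-yl)-3-(Pyr-methyl)-4,6-bis(triisopropylsilyloxy)phenyl]-2-methylpropan-1-ol (racemic) | CC(C)C(O)c1c(O)c(Cc2c(OCOCC[Si](C)(C)C)c(C)c(CC)oc2=O)c(O[Si](C(C)C)(C(C)C)C(C)C)c(CC=C(C)C)c1O[Si](C(C)C)(C(C)C)C(C)C | intermediate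
25 | 1-[2-hydroxy-5-(3-methylbut-2-en-1-yl)-3-(Pyr-methyl)-4,6-bis(triisopropylsilyloxy)phenyl]-2-methylpropan-1-one | CC(C)C(=O)c1c(O)c(Cc2c(OCOCC[Si](C)(C)C)c(C)c(CC)oc2=O)c(O[Si](C(C)C)(C(C)C)C(C)C)c(CC=C(C)C)c1O[Si](C(C)C)(C(C)C)C(C)C | intermediate
26 | 6-ethyl-4-hydroxy-5-methyl-3-{[2,4,6-trihydroxy-3-(3-methylbut-2-en-1-yl)-5-(2-methylpropanoyl)phenyl]methyl}-2H-pyran-2-one | CCc1oc(=O)c(Cc2c(O)c(CC=C(C)C)c(O)c(C(=O)C(C)C)c2O)c(O)c1C | target

**Count and risks**

Total steps: 13. Longest linear sequence: 9 steps (1, 2, 4, 5, 9, 10, 11, 12, 13).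

Step 9. The push–pull 3-siloxycyclobutenone may open to the vinylketene only at temperatures where the siloxyalkyne isomerises to a silylketene by silyl shift, or the phenol formed may be acylated by further vinylketene. The fallback gives up ring construction and joins two preformed halves through a formaldehyde-derived methylene bridge, which is known chemistry for acylphloroglucinol–pyranone pairs. It sets out from 5 and 10 and returns at 26. Silyl enol ether 5 with malonyl dichloride would give 6-ethyl-4-hydroxy-5-methyl-2H-pyran-2-one F1. Phloroglucinol would be C-acylated with isobutyryl chloride and AlCl3 to 2-methyl-1-(2,4,6-trihydroxyphenyl)propan-1-one F2, and C-prenylation of F2 with prenyl bromide 10 in aqueous KOH would give 2-methyl-1-[2,4,6-trihydroxy-3-(3-methylbut-2-en-1-yl)phenyl]propan-1-one F3. Condensing F1 and F3 with paraformaldehyde would place the CH2 bridge on the one free ring carbon of F3 and give 26 directly, with homodimers to be separated.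

Step 5. The dilithio salt may be too insoluble for complete metalation and oxidation, or the silyl triflate and the chloromethyl ether may be distributed unselectively between the two oxyanions. The fallback protects first and makes the acetylide without an amide base; it sets out from 6 and returns at 9. Alkylation of 6 with SEM chloride and i-Pr2NEt would give 6-ethyl-5-methyl-3-(prop-2-yn-1-yl)-4-{[2-(trimethylsilyl)ethoxy]methoxy}-2H-pyran-2-one F4. Bromination of the alkyne terminus with N-bromosuccinimide and catalytic AgNO3 would give 3-(3-bromoprop-2-yn-1-yl)-6-ethyl-5-methyl-4-{[2-(trimethylsilyl)ethoxy]methoxy}-2H-pyran-2-one F5. Bromine–lithium exchange on F5 with t-BuLi at −100 °C, which is faster than deprotonation of the 6-ethyl group or carbonyl addition, followed by the same peroxide oxidation and silylation, would give 9.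

Step 11. β-Hydride reduction of the hindered, chelated aldehyde or attack of the Grignard reagent on the ring B lactone may compete with addition. The fallback bypasses the aldehyde; it sets out from 21 and returns at 24. The bromomagnesium phenoxide of 21 (EtMgBr, 1 equiv, toluene) would be treated with isobutyraldehyde, and ortho-specific hydroxyalkylation through the magnesium chelate would form the bond from position 5 of ring A to the carbinol carbon directly, with no carbon nucleophile exposed to the pyranone.

**Further compounds**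

F1 | step 9 | 6-ethyl-4-hydroxy-5-methyl-2H-pyran-2-one | CCc1oc(=O)cc(O)c1C
F2 | step 9 | 2-methyl-1-(2,4,6-trihydroxyphenyl)propan-1-one | CC(C)C(=O)c1c(O)cc(O)cc1O
F3 | step 9 | 2-methyl-1-[2,4,6-trihydroxy-3-(3-methylbut-2-en-1-yl)phenyl]propan-1-one | CC(C)C(=O)c1c(O)cc(O)c(CC=C(C)C)c1O
F4 | step 5 | 6-ethyl-5-methyl-3-(prop-2-yn-1-yl)-4-{[2-(trimethylsilyl)ethoxy]methoxy}-2H-pyran-2-one | CCc1oc(=O)c(CC#C)c(OCOCC[Si](C)(C)C)c1C
F5 | step 5 | 3-(3-bromoprop-2-yn-1-yl)-6-ethyl-5-methyl-4-{[2-(trimethylsilyl)ethoxy]methoxy}-2H-pyran-2-one | CCc1oc(=O)c(CC#CBr)c(OCOCC[Si](C)(C)C)c1C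
F0 | step 11 | none | none
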